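**Plan**

1. Retrosynthetic cuts: the C7–O bond of the hydroperoxide (back to the 7(11)-en-8-one), C7–C11 (acetone), the two ester C–O bonds and the C3/C4 oxygens (back to a Δ3 olefin), the C8 carbonyl (back to C8=CH2), then C9–C10, and last C6–C7 of the side chain.
2. Enabling feature: the six carbons of ring A (C1–C5, C10) carry the substituents of a 2,4-dimethylphenol (oxygen on C3, methyls on C4 and C10) with C10 para to the oxygen; with ring A aromatic, C10 is a nucleophilic phenoxide carbon and ring B (C5–C10) can be closed onto it at C9 from an allyl unit whose central carbon is C8.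
3. Forward order: arene (ring A) first; chain joined at C6–C7 by dianion alkylation; ring B closed by palladium-allyl dearomatisation; ring A reduced; C8 ketone and isopropylidene; diol; esters; hydroperoxide last.
4. Stereochemistry: C10 from the chiral diphosphine on palladium; C5 from dissolving-metal protonation anti to the C10 methyl; C3 and C4 from osmylation on the face away from that methyl; C7 from singlet-oxygen attack on the same α face.

Key step: step 8

Remark: eudesmane numbering is used for the decalin carbons (C14 = methyl on C10, C15 = methyl on C4), and α denotes the face opposite C14.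

**Route**

Step 1
Reactants: 1 2,6-dimethylbenzoic acid
Product: 2 3-bromo-2,6-dimethylbenzoic acid
Conditions: NBS (1.05 equiv), conc. H2SO4, rt, dark
Reagents that add atoms: N-bromosuccinimide, O=C1CCC(=O)N1Br
Why: Electrophilic aromatic bromination goes to C3, the only kind of position that is ortho to one methyl, para to the other and meta to the deactivating carboxyl, and the first bromine slows a second substitution.

Step 2
Reactants: 2 3-bromo-2,6-dimethylbenzoic acid
Product: 3 (3-bromo-2,6-dimethylphenyl)methanol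
Conditions: BH3·THF, THF, 0 °C → rt; aqueous work-up
Reagents that add atoms: none
Why: Borane reduction of a carboxylic acid runs through acyloxyboranes even for di-ortho-substituted benzoic acids and leaves the aryl bromide untouched.

Step 3
Reactants: 3 (3-bromo-2,6-dimethylphenyl)methanol
Product: 4 1-bromo-3-(bromomethyl)-2,4-dimethylbenzene
Conditions: PBr3, CH2Cl2, 0 °C
Reagents that add atoms: phosphorus tribromide, BrP(Br)Br
Why: Conversion of a benzylic alcohol into the bromide with PBr3 (phosphite ester, then bromide displacement) is routine and does not affect the aryl bromide.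

Step 4
Reactants: 4 1-bromo-3-(bromomethyl)-2,4-dimethylbenzene; 5 2-methylprop-2-en-1-ol
Product: 7 4-(3-bromo-2,6-dimethylphenyl)-2-methylidenebutan-1-ol, via lithium 2-(lithiomethyl)prop-2-en-1-olate 6 (not isolated)
Conditions: 5, n-BuLi (1.95 equiv per 5), TMEDA, Et2O, 0 °C → rt; then 4, THF, −78 → 0 °C
Reagents that add atoms: none
Why: C-alkylation of the allylic C,O-dianion of methallyl alcohol by the benzylic bromide (dianion alkylation) forms C6–C7 and delivers the free 2-substituted allylic alcohol directly, while the slight deficit of n-BuLi avoids bromine–lithium exchange at the aryl bromide.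

Step 5
Reactants: 7 4-(3-bromo-2,6-dimethylphenyl)-2-methylidenebutan-1-ol
Product: 10 3-[3-(hydroxymethyl)but-3-en-1-yl]-2,4-dimethylphenol, via aryllithium alkoxide 8 (not isolated), via dimethyl arylboronate 9 (not isolated)
Conditions: n-BuLi (2.2 equiv), THF, −78 °C; B(OMe)3, −78 °C → rt; 30% H2O2, aq NaOH, 0 °C → rt
Reagents that add atoms: hydrogen peroxide, OO
Why: Alkoxide formation, bromine–lithium exchange, borylation and oxidative boron-to-oxygen 1,2-migration (ipso-hydroxylation of an arylboronate) place the phenol oxygen on C3 under conditions that do not touch the 1,1-disubstituted alkene.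

Step 6
Reactants: 10 3-[3-(hydroxymethyl)but-3-en-1-yl]-2,4-dimethylphenol
Product: 11 methyl 3-[3-(methoxycarbonyloxymethyl)but-3-en-1-yl]-2,4-dimethylphenyl carbonate
Conditions: ClCO2Me (2.5 equiv), pyridine, CH2Cl2, 0 °C → rt
Reagents that add atoms: methyl chloroformate, COC(=O)Cl
Why: Exhaustive acylation of both hydroxyls with a chloroformate avoids having to tell the phenol from the allylic alcohol at this stage.

Step 7
Reactants: 11 methyl 3-[3-(methoxycarbonyloxymethyl)but-3-en-1-yl]-2,4-dimethylphenyl carbonate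
Product: 12 3-[3-(methoxycarbonyloxymethyl)but-3-en-1-yl]-2,4-dimethylphenol
Conditions: pyrrolidine (1.1 equiv), THF, 0 °C
Reagents that add atoms: none
Why: Chemoselective aminolysis cleaves the aryl carbonate, whose phenoxide is by far the better leaving group, and leaves the allylic methyl carbonate intact.

Step 8
Reactants: 12 3-[3-(methoxycarbonyloxymethyl)but-3-en-1-yl]-2,4-dimethylphenol
Product: 13 (4aS)-1,4a-dimethyl-6-methylidene-5,6,7,8-tetrahydronaphthalen-2(4aH)-one
Conditions: Pd2(dba)3·CHCl3 (2.5 mol %), trans-N,N'-bis[2-(diphenylphosphanyl)benzoyl]cyclohexane-1,2-diamine (7.5 mol %, the antipode that gives 4aS), toluene (0.02 M), rt → 40 °C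
Reagents that add atoms: none
Why: Zerovalent palladium ionises the allylic carbonate to a 2-alkyl π-allyl complex with loss of CO2, and the methoxide set free deprotonates the phenol; this is a Tsuji–Trost allylic alkylation run as an intramolecular dearomatisation, the closest known reaction types being the palladium-catalysed allylic dearomatisation of phenols to cyclohexadienones and methylenecycloalkane annulation with 2-(acyloxymethyl)allyl units. The para carbon C10 of the phenoxide attacks the allyl terminus C9 anti to palladium, which closes ring B as a six-membered carbocycle in a 6-exo-tet sense at C9: palladium leaves outside the ring, the central allyl carbon C8 stays in it and the other terminus becomes the exocyclic methylene. Since C10 bears a methyl group, the cross-conjugated dienone cannot tautomerise back to a phenol and the quaternary centre persists. The C10 configuration is controlled by the chiral diphosphine on palladium, which distinguishes the two faces of the flat phenoxide in the outer-sphere attack; the ligand antipode is the one that gives 4aS, and the sense of induction is to be established on the first run. The step needs carbon rather than oxygen alkylation and para rather than ortho attack: an O-alkylated product would be a strained meta-bridged ether and re-ionises under palladium, and C10 is the phenoxide carbon of highest coefficient with a free neighbour (C1–H), whereas C4 lies between the oxygen-bearing C3 and the tether-bearing C5.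

Step 9
Reactants: 13 (4aS)-1,4a-dimethyl-6-methylidene-5,6,7,8-tetrahydronaphthalen-2(4aH)-one
Product: 14 (4aR)-1,4a-dimethyl-6-methylidene-4,4a,5,6,7,8-hexahydronaphthalen-2(3H)-one
Conditions: LiBH(s-Bu)3, THF, −78 °C; aq NH4Cl
Reagents that add atoms: none
Why: Conjugate (1,4) hydride reduction with a bulky trialkylborohydride attacks only C1 of the disubstituted enone arm, the tetrasubstituted C4=C5 arm and the isolated methylene being inert, and C-protonation of the cross-conjugated dienolate at C2 returns the Δ4-3-ketone.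

Step 10
Reactants: 14 (4aR)-1,4a-dimethyl-6-methylidene-4,4a,5,6,7,8-hexahydronaphthalen-2(3H)-one
Product: 16 (4aR,8aR)-1,4a-dimethyl-6-methylidene-3,4,4a,5,6,7,8,8a-octahydronaphthalen-2-yl trifluoromethanesulfonate, via C3–C4 lithium enolate 15 (not isolated)
Conditions: Li, NH3(l)/THF, t-BuOH (1.0 equiv), −78 °C; evaporate NH3; PhNTf2, THF, 0 °C → rt
Reagents that add atoms: N-phenylbis(trifluoromethanesulfonimide), O=S(=O)(N(c1ccccc1)S(=O)(=O)C(F)(F)F)C(F)(F)F
Why: Dissolving-metal (Birch-type) reduction of the enone protonates C5 axially to give the trans ring fusion (H5 anti to the C10 methyl) and, regiospecifically, the C3–C4 enolate, which is trapped on oxygen as the enol triflate while the isolated methylene is not reduced.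

Step 11
Reactants: 16 (4aR,8aR)-1,4a-dimethyl-6-methylidene-3,4,4a,5,6,7,8,8a-octahydronaphthalen-2-yl trifluoromethanesulfonate
Product: 18 (4aR,8aR)-1,4a-dimethyl-6-oxo-3,4,4a,5,6,7,8,8a-octahydronaphthalen-2-yl trifluoromethanesulfonate, via spiro ozonide 17 (not isolated)
Conditions: O3 (1 equiv), CH2Cl2, −78 °C; PPh3, −78 °C → rt
Reagents that add atoms: ozone, [O-][O+]=O
Why: Ozonolysis with reductive work-up cleaves the electron-rich 1,1-disubstituted methylene to the C8 ketone, whereas the enol triflate double bond is strongly deactivated by the sulfonate and is not attacked.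

Step 12
Reactants: 18 (4aR,8aR)-1,4a-dimethyl-6-oxo-3,4,4a,5,6,7,8,8a-octahydronaphthalen-2-yl trifluoromethanesulfonate
Product: 19 (4aR,8aR)-5,8a-dimethyl-3,4,4a,7,8,8a-hexahydronaphthalen-2(1H)-one
Conditions: Pd(OAc)2 (5 mol %), PPh3 (10 mol %), n-Bu3N, HCO2H, DMF, 60 °C
Reagents that add atoms: none
Why: Palladium-catalysed formate reduction of an enol triflate (oxidative addition, formate decarboxylation, C–H reductive elimination) replaces the triflate by hydrogen without moving the double bond, which gives the Δ3 olefin and leaves the saturated ketone alone.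

Step 13
Reactants: 19 (4aR,8aR)-5,8a-dimethyl-3,4,4a,7,8,8a-hexahydronaphthalen-2(1H)-one; 20 acetone
Product: 22 (3R,4aR,8aR)-3-(2-hydroxypropan-2-yl)-5,8a-dimethyl-3,4,4a,7,8,8a-hexahydronaphthalen-2(1H)-one, via C7–C8 lithium enolate 21 (not isolated)
Conditions: LiN(iPr)2 (1.05 equiv), THF, −78 °C; acetone, −78 °C; AcOH quench at −78 °C
Reagents that add atoms: none
Why: Kinetic deprotonation takes place at C7 rather than at C9, which is neopentylic next to quaternary C10, and aldol addition of the lithium enolate to acetone forms C7–C11; the C7 configuration (drawn with the side chain equatorial) is of no consequence because it is removed in the next step.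

Step 14
Reactants: 22 (3R,4aR,8aR)-3-(2-hydroxypropan-2-yl)-5,8a-dimethyl-3,4,4a,7,8,8a-hexahydronaphthalen-2(1H)-one
Product: 24 (5R,10R)-eudesma-3,7(11)-dien-8-one, via tertiary mesylate 23 (not isolated)
Conditions: MsCl, Et3N, CH2Cl2, 0 °C; then DBU, rt
Reagents that add atoms: none
Why: Sulfene-mediated mesylation of the tertiary aldol and base-induced E1cB elimination (aldol dehydration) give the conjugated isopropylidene ketone, and DBU brings any isopropenyl isomer into conjugation without acid that could move the Δ3 olefin.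

Step 15
Reactants: 24 (5R,10R)-eudesma-3,7(11)-dien-8-one
Product: 25 (3R,4S,5R,10R)-3,4-dihydroxyeudesm-7(11)-en-8-one
Conditions: OsO4 (2 mol %), NMO, acetone/H2O, rt
Reagents that add atoms: N-methylmorpholine N-oxide, C[N+]1([O-])CCOCC1 (oxygen passed on through osmium tetroxide, O=[Os](=O)(=O)=O)
Why: Catalytic syn-dihydroxylation (Upjohn conditions) takes the electron-rich trisubstituted Δ3 olefin in preference to the electron-poor tetrasubstituted enone double bond and adds from the α face, anti to the axial C10 methyl, which sets C3 and C4 as the cis-3α,4α-diol with the C4 methyl β.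

Step 16
Reactants: 25 (3R,4S,5R,10R)-3,4-dihydroxyeudesm-7(11)-en-8-one; 26 angelic acid [(Z)-2-methylbut-2-enoic acid]
Product: 28 3α-angeloyloxy-4α-hydroxyeudesm-7(11)-en-8-one, via angelic 2,4,6-trichlorobenzoic anhydride 27 (not isolated)
Conditions: 26, 2,4,6-trichlorobenzoyl chloride, Et3N, toluene, rt; then 25, toluene, 80 °C
Reagents that add atoms: none
Why: Yamaguchi-type mixed-anhydride esterification without a nucleophilic catalyst acylates the secondary C3 hydroxyl only (the tertiary C4 hydroxyl does not react) and should keep the Z geometry of the angelate, which nucleophilic acyl-transfer catalysts tend to isomerise to the tiglate.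

Step 17
Reactants: 28 3α-angeloyloxy-4α-hydroxyeudesm-7(11)-en-8-one
Product: 29 4α-acetoxy-3α-angeloyloxyeudesm-7(11)-en-8-one
Conditions: Ac2O, Sc(OTf)3 (5 mol %), MeCN, −20 °C
Reagents that add atoms: acetic anhydride, CC(=O)OC(C)=O
Why: Lewis-acid-catalysed acetylation with Sc(OTf)3 acylates hindered tertiary alcohols at low temperature, where neither elimination at C4 nor isomerisation of the angelate is expected.

Step 18
Reactants: 29 4α-acetoxy-3α-angeloyloxyeudesm-7(11)-en-8-one
Product: 30 4α-acetoxy-3α-angeloyloxy-7α-hydroperoxyeudesm-11-en-8-one (CNP0360871.1)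
Conditions: O2, tetraphenylporphyrin (cat.), visible light, CH2Cl2, 0 °C
Reagents that add atoms: dioxygen, O=O
Why: In this Schenck ene reaction of singlet oxygen with the s-cis-locked α-isopropylidene ketone, attack on the open α face (anti to the axial C10 and C4 methyls) can only abstract a hydrogen of an isopropylidene methyl because H6α is equatorial and lies in the alkene plane, so oxygen should end on C7 as the 7α-hydroperoxide with the double bond moved to C11=C12, while the electron-poor angelate does not compete.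

**Compound list**

1 | 2,6-dimethylbenzoic acid | Cc1cccc(C)c1C(=O)O | starting material
2 | 3-bromo-2,6-dimethylbenzoic acid | Cc1ccc(Br)c(C)c1C(=O)O | intermediate
3 | (3-bromo-2,6-dimethylphenyl)methanol | Cc1ccc(Br)c(C)c1CO | intermediate
4 | 1-bromo-3-(bromomethyl)-2,4-dimethylbenzene | Cc1ccc(Br)c(C)c1CBr | intermediate
5 | 2-methylprop-2-en-1-ol | C=C(C)CO | starting material
6 | lithium 2-(lithiomethyl)prop-2-en-1-olate | [Li]CC(=C)CO[Li] | intermediate
7 | 4-(3-bromo-2,6-dimethylphenyl)-2-methylidenebutan-1-ol | Cc1ccc(Br)c(C)c1CCC(=C)CO | intermediate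
8 | lithium 4-(3-lithio-2,6-dimethylphenyl)-2-methylidenebutan-1-olate | Cc1ccc([Li])c(C)c1CCC(=C)CO[Li] | intermediate
9 | lithium 4-[3-(dimethoxyboranyl)-2,6-dimethylphenyl]-2-methylidenebutan-1-olate | Cc1ccc(B(OC)OC)c(C)c1CCC(=C)CO[Li] | intermediate
10 | 3-[3-(hydroxymethyl)but-3-en-1-yl]-2,4-dimethylphenol | Cc1ccc(O)c(C)c1CCC(=C)CO | intermediate
11 | methyl 3-[3-(methoxycarbonyloxymethyl)but-3-en-1-yl]-2,4-dimethylphenyl carbonate | Cc1ccc(OC(=O)OC)c(C)c1CCC(=C)COC(=O)OC | intermediate
12 | 3-[3-(methoxycarbonyloxymethyl)but-3-en-1-yl]-2,4-dimethylphenol | Cc1ccc(O)c(C)c1CCC(=C)COC(=O)OC | intermediate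
13 | (4aS)-1,4a-dimethyl-6-methylidene-5,6,7,8-tetrahydronaphthalen-2(4aH)-one | C=C1CCC2=C(C)C(=O)C=C[C@]2(C)C1 | intermediate
14 | (4aR)-1,4a-dimethyl-6-methylidene-4,4a,5,6,7,8-hexahydronaphthalen-2(3H)-one | C=C1CCC2=C(C)C(=O)CC[C@]2(C)C1 | intermediate
15 | lithium (4aR,8aR)-1,4a-dimethyl-6-methylidene-3,4,4a,5,6,7,8,8a-octahydronaphthalen-2-olate | C=C1CC[C@H]2C(C)=C(O[Li])CC[C@]2(C)C1 | intermediate
16 | (4aR,8aR)-1,4a-dimethyl-6-methylidene-3,4,4a,5,6,7,8,8a-octahydronaphthalen-2-yl trifluoromethanesulfonate | C=C1CC[C@H]2C(C)=C(OS(=O)(=O)C(F)(F)F)CC[C@]2(C)C1 | intermediate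
17 | spiro-1,2,4-trioxolane (ozonide) of 16 at C8, mixture at the spiro carbon | O1COOC12CC[C@H]3C(C)=C(OS(=O)(=O)C(F)(F)F)CC[C@]3(C)C2 | intermediate
18 | (4aR,8aR)-1,4a-dimethyl-6-oxo-3,4,4a,5,6,7,8,8a-octahydronaphthalen-2-yl trifluoromethanesulfonate | O=C1CC[C@H]2C(C)=C(OS(=O)(=O)C(F)(F)F)CC[C@]2(C)C1 | intermediate
19 | (4aR,8aR)-5,8a-dimethyl-3,4,4a,7,8,8a-hexahydronaphthalen-2(1H)-one | O=C1CC[C@H]2C(C)=CCC[C@]2(C)C1 | intermediate
20 | acetone | CC(C)=O | starting material
21 | lithium (4aR,8aR)-5,8a-dimethyl-1,4,4a,7,8,8a-hexahydronaphthalen-2-olate | [Li]OC1=CC[C@H]2C(C)=CCC[C@]2(C)C1 | intermediate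
22 | (3R,4aR,8aR)-3-(2-hydroxypropan-2-yl)-5,8a-dimethyl-3,4,4a,7,8,8a-hexahydronaphthalen-2(1H)-one | O=C1[C@@H](C(C)(C)O)C[C@H]2C(C)=CCC[C@]2(C)C1 | intermediate
23 | methanesulfonate of the tertiary hydroxyl of 22 | O=C1[C@@H](C(C)(C)OS(C)(=O)=O)C[C@H]2C(C)=CCC[C@]2(C)C1 | intermediate
24 | (5R,10R)-eudesma-3,7(11)-dien-8-one | CC(C)=C1C[C@@H]2[C@](C)(CCC=C2C)CC1=O | intermediate
25 | (3R,4S,5R,10R)-3,4-dihydroxyeudesm-7(11)-en-8-one (3α,4α-diol) | CC(C)=C1C[C@@H]2[C@](C)(CC[C@@H](O)[C@@]2(C)O)CC1=O | intermediate
26 | angelic acid, (Z)-2-methylbut-2-enoic acid | C/C=C(/C)C(=O)O | starting material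
27 | (Z)-2-methylbut-2-enoic 2,4,6-trichlorobenzoic anhydride | C/C=C(/C)C(=O)OC(=O)c1c(Cl)cc(Cl)cc1Cl | intermediate
28 | (3R,4S,5R,10R)-4-hydroxy-8-oxoeudesm-7(11)-en-3-yl (Z)-2-methylbut-2-enoate | CC(C)=C1C[C@@H]2[C@](C)(CC[C@@H](OC(=O)/C(C)=C\C)[C@@]2(C)O)CC1=O | intermediate
29 | (3R,4S,5R,10R)-4-acetoxy-8-oxoeudesm-7(11)-en-3-yl (Z)-2-methylbut-2-enoate | CC(C)=C1C[C@@H]2[C@](C)(CC[C@@H](OC(=O)/C(C)=C\C)[C@@]2(C)OC(C)=O)CC1=O | intermediate
30 | (3R,4S,5R,7S,10R)-4-acetoxy-7-hydroperoxy-8-oxoeudesm-11-en-3-yl (Z)-2-methylbut-2-enoate | C=C(C)[C@@]1(OO)C[C@@H]2[C@](C)(CC[C@@H](OC(=O)/C(C)=C\C)[C@@]2(C)OC(C)=O)CC1=O | target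

**Count**

Total steps: 18. Longest linear sequence: 18 steps (1 → 30); compounds 5, 20 and 26 enter as purchased materials.

**Steps most likely to fail**

Step 8. The ring closure may discriminate the two phenoxide faces poorly (low enantiomeric purity) or give some ortho attack at C4. The fallback sets out from 10 and returns at 13. Corey–Kim chlorination (N-chlorosuccinimide, Me2S, CH2Cl2, −20 °C) converts only the allylic alcohol of 10 into 3-[3-(chloromethyl)but-3-en-1-yl]-2,4-dimethylphenol F1. KOt-Bu in t-BuOH at high dilution then effects the classical metal-free intramolecular para C-alkylation of the phenoxide to racemic 1,4a-dimethyl-6-methylidene-5,6,7,8-tetrahydronaphthalen-2(4aH)-one F2. The enantiomers are separated by preparative chromatography on a chiral stationary phase; the (4aS) enantiomer is 13.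

Step 18. Hydrogen abstraction may instead occur at C6 from the β face (the position geminal to the carbonyl), which would put the hydroperoxide on C11, or the electron-poor enone may react too slowly. The fallback sets out from 29 and returns at 30; it takes the carbonyl out of play during the ene reaction.
- Luche reduction (NaBH4, CeCl3·7H2O, MeOH, −40 °C) should give, by hydride attack anti to the C10 methyl, 4α-acetoxy-3α-angeloyloxyeudesm-7(11)-en-8β-ol F3.
- Et3SiOTf and 2,6-lutidine give its triethylsilyl ether F4, whose axial silyloxy group adds to the shielding of the β face.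
- Photooxygenation (O2, tetraphenylporphyrin, light, CH2Cl2) of this electron-rich tetrasubstituted olefin from the α face gives 4α-acetoxy-3α-angeloyloxy-7α-hydroperoxy-8β-(triethylsilyloxy)eudesm-11-ene F5.
- HF·pyridine in THF frees 4α-acetoxy-3α-angeloyloxy-7α-hydroperoxyeudesm-11-en-8β-ol F6.
- Dess–Martin oxidation (NaHCO3, CH2Cl2, 0 °C) of the secondary alcohol gives 30.

Step 16. The activated angeloyl unit may isomerise to the tigloyl unit, or the hindered axial hydroxyl may not be acylated. The fallback sets out from 25 and returns at 28; it builds the Z olefin on the substrate. Carbodiimide coupling (EDC, DMAP, CH2Cl2) of 25 with 2-[bis(2,2,2-trifluoroethoxy)phosphoryl]propanoic acid gives the 3-O-[2-[bis(2,2,2-trifluoroethoxy)phosphoryl]propanoyl] ester of 25 F7 (epimers at the phosphonate carbon). Z-selective Horner–Wadsworth–Emmons olefination in the Still–Gennari manner (KN(SiMe3)2, 18-crown-6, THF, −78 °C, acetaldehyde) then gives 28.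

**Further compounds**

F1 | step 8 | 3-[3-(chloromethyl)but-3-en-1-yl]-2,4-dimethylphenol | Cc1ccc(O)c(C)c1CCC(=C)CCl
F2 | step 8 | racemic 1,4a-dimethyl-6-methylidene-5,6,7,8-tetrahydronaphthalen-2(4aH)-one | C=C1CCC2=C(C)C(=O)C=CC2(C)C1
F3 | step 18 | 4α-acetoxy-3α-angeloyloxyeudesm-7(11)-en-8β-ol | CC(C)=C1C[C@@H]2[C@](C)(CC[C@@H](OC(=O)/C(C)=C\C)[C@@]2(C)OC(C)=O)C[C@H]1O
F4 | step 18 | 4α-acetoxy-3α-angeloyloxy-8β-(triethylsilyloxy)eudesm-7(11)-ene | CC(C)=C1C[C@@H]2[C@](C)(CC[C@@H](OC(=O)/C(C)=C\C)[C@@]2(C)OC(C)=O)C[C@H]1O[Si](CC)(CC)CC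
F5 | step 18 | 4α-acetoxy-3α-angeloyloxy-7α-hydroperoxy-8β-(triethylsilyloxy)eudesm-11-ene | C=C(C)[C@@]1(OO)C[C@@H]2[C@](C)(CC[C@@H](OC(=O)/C(C)=C\C)[C@@]2(C)OC(C)=O)C[C@H]1O[Si](CC)(CC)CC
F6 | step 18 | 4α-acetoxy-3α-angeloyloxy-7α-hydroperoxyeudesm-11-en-8β-ol | C=C(C)[C@@]1(OO)C[C@@H]2[C@](C)(CC[C@@H](OC(=O)/C(C)=C\C)[C@@]2(C)OC(C)=O)C[C@H]1O
F7 | step 16 | (3R,4S,5R,10R)-4-hydroxy-8-oxoeudesm-7(11)-en-3-yl 2-[bis(2,2,2-trifluoroethoxy)phosphoryl]propanoate | CC(C)=C1C[C@@H]2[C@](C)(CC[C@@H](OC(=O)C(C)P(=O)(OCC(F)(F)F)OCC(F)(F)F)[C@@]2(C)O)CC1=O
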